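## Retrosynthetic overview

1. The target comes from a last-step oxidation of a β-hydroxy-γ-lactone (secondary alcohol → enolised β-keto lactone). The furan ring is bought in 3-bromofuran 1, so the furanone is the only ring made.
2. A C(sp3)–C(sp2) cut between the CH2CH2 next to the methyl stereocentre and the nearer trisubstituted alkene (B-alkyl Suzuki–Miyaura) gives a vinyl-bearing hydroxy-lactone (west) and an (E,E)-dienyl iodide (east).
3. The lactone ring is closed before the fragment union: C3–C4 bond by a SmI2-mediated intramolecular aldol (Reformatsky type) of an α-(2-bromopropanoyloxy) aldehyde.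
4. West: the methyl centre comes from (S)-β-citronellene 2 (selective ozonolysis); the carbinol centre is set by L-proline α-aminoxylation.
5. East: from 1 by oxetane opening, acetylide alkylation and two Zr-catalysed carboalumination–iodination cycles joined by a Negishi coupling.

Assumption: commercial (S)-β-citronellene is taken as enantiopure; any minor diastereomer from a lower-ee lot is removed at diol 17.

## Eastern fragment

Step 1
Reactants: 1 3-bromofuran
Product: 4 3-(furan-3-yl)propan-1-ol, via furan-3-yllithium 3 (not isolated)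
Conditions: n-BuLi, THF, −78 °C; then oxetane, BF3·OEt2, −78 °C
Reagents that add atoms: oxetane (C1COC1)
Why: Bromine–lithium exchange gives the 3-lithiofuran (kept at −78 °C so it does not isomerise to the 2-lithio species), which opens BF3-activated oxetane by SN2 ring opening to attach the three-carbon alcohol arm.

Step 2
Reactants: 4 3-(furan-3-yl)propan-1-ol
Product: 5 3-(3-iodopropyl)furan
Conditions: I2, PPh3, imidazole, CH2Cl2, 0 °C → rt
Reagents that add atoms: iodine (II)
Why: Appel-type iodination converts the primary alcohol into the iodide under buffered conditions that the acid-sensitive furan tolerates.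

Step 3
Reactants: 5 3-(3-iodopropyl)furan
Product: 6 3-(pent-4-yn-1-yl)furan
Conditions: LiC≡CH·H2NCH2CH2NH2, DMSO, 10 °C → rt
Reagents that add atoms: lithium acetylide–ethylenediamine complex ([Li+].[C-]#C.NCCN)
Why: SN2 alkylation of acetylide by the unhindered primary iodide gives the terminal alkyne needed for carbometalation.

Step 4
Reactants: 6 3-(pent-4-yn-1-yl)furan
Product: 8 3-[(4E)-5-iodo-4-methylpent-4-en-1-yl]furan, via alkenylalane 7 (not isolated)
Conditions: Me3Al, Cp2ZrCl2 (25 mol %), CH2Cl2, 0 °C → rt; then I2, THF, −30 → 0 °C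
Reagents that add atoms: trimethylaluminium (C[Al](C)C), iodine (II)
Why: Negishi zirconium-catalysed carboalumination adds Me and Al syn across the alkyne with methyl at the internal carbon, and iodinolysis of the C–Al bond with retention fixes the E trisubstituted alkene.

Step 5
Reactants: 8 3-[(4E)-5-iodo-4-methylpent-4-en-1-yl]furan
Product: 9 [(5E)-9-(furan-3-yl)-6-methylnon-5-en-1-yn-1-yl]trimethylsilane
Conditions: BrCH2CH2C≡CSiMe3, Zn dust, LiCl, THF, 50 °C; then 8, Pd(PPh3)4 (3 mol %), THF, rt
Reagents that add atoms: (4-bromobut-1-yn-1-yl)trimethylsilane (C[Si](C)(C)C#CCCBr)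
Why: Negishi cross-coupling of the homopropargylzinc reagent with the alkenyl iodide forms the C(sp3)–C(sp2) bond with full retention of the E geometry, the silyl group masking the acidic alkyne C–H.

Step 6
Reactants: 9 [(5E)-9-(furan-3-yl)-6-methylnon-5-en-1-yn-1-yl]trimethylsilane
Product: 10 3-[(4E)-4-methylnon-4-en-8-yn-1-yl]furan
Conditions: K2CO3 (cat.), MeOH, rt
Reagents that add atoms: none
Why: Methanolysis of the alkynyl C–Si bond (protodesilylation) frees the terminal alkyne without touching the alkene or the furan.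

Step 7
Reactants: 10 3-[(4E)-4-methylnon-4-en-8-yn-1-yl]furan
Product: 12 3-[(4E,8E)-9-iodo-4,8-dimethylnona-4,8-dien-1-yl]furan, via dienylalane 11 (not isolated)
Conditions: Me3Al, Cp2ZrCl2 (25 mol %), CH2Cl2, 0 °C → rt; then I2, THF, −30 → 0 °C
Reagents that add atoms: trimethylaluminium (C[Al](C)C), iodine (II)
Why: A second Negishi carboalumination–iodinolysis acts only on the terminal alkyne (the trisubstituted alkene is inert) and sets the second E trisubstituted alkene as its alkenyl iodide.

## Western fragment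

Step 8
Reactants: 2 (3S)-3,7-dimethylocta-1,6-diene
Product: 14 (4S)-4-methylhex-5-enal, via ozonide 13 (not isolated)
Conditions: O3/O2, CH2Cl2, −78 °C (Sudan Red 7B end point); then Me2S, −78 °C → rt
Reagents that add atoms: ozone ([O-][O+]=O)
Why: Chemoselective ozonolysis cleaves the electron-rich trisubstituted alkene much faster than the monosubstituted vinyl group, and reductive work-up gives the aldehyde with the methyl stereocentre from the chiral pool untouched.

Step 9
Reactants: 14 (4S)-4-methylhex-5-enal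
Product: 16 (2R,4S)-4-methyl-2-[(phenylamino)oxy]hex-5-en-1-ol, via aminoxy aldehyde 15 (not isolated)
Conditions: PhNO, L-proline (20 mol %), DMSO, rt; then NaBH4, MeOH, 0 °C
Reagents that add atoms: nitrosobenzene (O=Nc1ccccc1)
Why: Proline-catalysed α-aminoxylation sets the 2R carbinol centre (future ring C5) under catalyst control through O-selective attack of nitrosobenzene on one face of the L-proline enamine, and borohydride reduces the labile aldehyde in the same pot.

Step 10
Reactants: 16 (2R,4S)-4-methyl-2-[(phenylamino)oxy]hex-5-en-1-ol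
Product: 17 (2R,4S)-4-methylhex-5-ene-1,2-diol
Conditions: Zn dust, AcOH/EtOH, rt
Reagents that add atoms: none
Why: Reductive cleavage of the weak N–O bond by zinc in acetic acid releases the secondary alcohol without affecting the alkene or the stereocentres.

Step 11
Reactants: 17 (2R,4S)-4-methylhex-5-ene-1,2-diol
Product: 18 (2R,4S)-1-[(tert-butyldimethylsilyl)oxy]-4-methylhex-5-en-2-ol
Conditions: TBSCl (1.05 equiv), imidazole, CH2Cl2, −10 °C
Reagents that add atoms: tert-butyldimethylsilyl chloride (CC(C)(C)[Si](C)(C)Cl)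
Why: Silylation is selective for the less hindered primary hydroxyl, leaving the secondary one free for acylation.

Step 12
Reactants: 18 (2R,4S)-1-[(tert-butyldimethylsilyl)oxy]-4-methylhex-5-en-2-ol
Product: 19 (2R,4S)-1-[(tert-butyldimethylsilyl)oxy]-4-methylhex-5-en-2-yl 2-bromopropanoate (both epimers at CHBr)
Conditions: 2-bromopropanoyl bromide, pyridine, CH2Cl2, −20 → 0 °C
Reagents that add atoms: 2-bromopropanoyl bromide (CC(Br)C(Br)=O)
Why: O-acylation installs the latent propanoate enolate on the secondary oxygen; the racemic CHBr centre does not matter because it becomes sp2 in the final product.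

Step 13
Reactants: 19 (2R,4S)-1-[(tert-butyldimethylsilyl)oxy]-4-methylhex-5-en-2-yl 2-bromopropanoate
Product: 20 (2R,4S)-1-hydroxy-4-methylhex-5-en-2-yl 2-bromopropanoate
Conditions: HF·pyridine, pyridine/THF, 0 °C; used at once
Reagents that add atoms: none
Why: Fluoride-mediated desilylation under weakly acidic buffered conditions frees the primary alcohol while suppressing the base-promoted 1,2-acyl migration.

Step 14
Reactants: 20 (2R,4S)-1-hydroxy-4-methylhex-5-en-2-yl 2-bromopropanoate
Product: 21 (2R,4S)-4-methyl-1-oxohex-5-en-2-yl 2-bromopropanoate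
Conditions: Dess–Martin periodinane, pyridine, CH2Cl2, 0 °C; used crude
Reagents that add atoms: none
Why: Dess–Martin oxidation gives the α-acyloxy aldehyde under near-neutral conditions, so the epimerisable α-centre is not exposed to base or silica.

Step 15
Reactants: 21 (2R,4S)-4-methyl-1-oxohex-5-en-2-yl 2-bromopropanoate
Product: 23 (5R)-4-hydroxy-3-methyl-5-[(2S)-2-methylbut-3-en-1-yl]oxolan-2-one (mixture at C3/C4), via samarium enolate 22 (not isolated)
Conditions: SmI2 (2.5 equiv), THF, −78 °C (21 added slowly); then pH 7 buffer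
Reagents that add atoms: none
Why: SmI2 reduces the C–Br bond to a samarium enolate that adds to the neighbouring aldehyde in an intramolecular aldol (Reformatsky-type) closure of the five-membered lactone without any base, so the C5 centre from step 9 is kept and the new C3/C4 centres, formed as a mixture, are erased in step 17.

## Fragment union and end game

Step 16
Reactants: 23 (5R)-4-hydroxy-3-methyl-5-[(2S)-2-methylbut-3-en-1-yl]oxolan-2-one; 12 3-[(4E,8E)-9-iodo-4,8-dimethylnona-4,8-dien-1-yl]furan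
Product: 25 (5R)-5-[(2R,5E,9E)-13-(furan-3-yl)-2,6,10-trimethyltrideca-5,9-dien-1-yl]-4-hydroxy-3-methyloxolan-2-one (mixture at C3/C4), via alkylborane 24 (not isolated)
Conditions: 9-BBN (2.2 equiv), THF, 0 °C → rt; then H2O, Cs2CO3, 12, Pd(dppf)Cl2 (5 mol %), AsPh3, DMF, rt; work-up at pH 4
Reagents that add atoms: none
Why: B-alkyl Suzuki–Miyaura coupling, in which 9-BBN hydroborates only the terminal vinyl group anti-Markovnikov and the primary alkyl group transfers to the alkenyl iodide with retention of the E geometry, the extra borane covering any consumption by the free hydroxyl.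

Step 17
Reactants: 25 (5R)-5-[(2R,5E,9E)-13-(furan-3-yl)-2,6,10-trimethyltrideca-5,9-dien-1-yl]-4-hydroxy-3-methyloxolan-2-one
Product: 26 (5R)-5-[(2R,5E,9E)-13-(furan-3-yl)-2,6,10-trimethyltrideca-5,9-dien-1-yl]-4-hydroxy-3-methylfuran-2(5H)-one (target)
Conditions: Dess–Martin periodinane (1.2 equiv), CH2Cl2, 0 °C → rt; work-up at pH 4–5
Reagents that add atoms: none
Why: Dess–Martin oxidation of the secondary alcohol gives the β-keto lactone, which enolises at once to the 4-hydroxyfuranone and so converges all C3/C4 diastereomers on one product while leaving the furan, both alkenes and the C5 and side-chain stereocentres untouched.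

## Compound list

1 | 3-bromofuran | Brc1ccoc1 | starting material
2 | (3S)-3,7-dimethylocta-1,6-diene [(S)-β-citronellene] | C=C[C@@H](C)CCC=C(C)C | starting material
3 | furan-3-yllithium | [Li]c1ccoc1 | intermediate (not isolated)
4 | 3-(furan-3-yl)propan-1-ol | OCCCc1ccoc1 | intermediate
5 | 3-(3-iodopropyl)furan | ICCCc1ccoc1 | intermediate
6 | 3-(pent-4-yn-1-yl)furan | C#CCCCc1ccoc1 | intermediate
7 | [(1E)-5-(furan-3-yl)-2-methylpent-1-en-1-yl]dimethylalumane | C[Al](C)/C=C(\C)CCCc1ccoc1 | intermediate (not isolated)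
8 | 3-[(4E)-5-iodo-4-methylpent-4-en-1-yl]furan | I/C=C(\C)CCCc1ccoc1 | intermediate
9 | [(5E)-9-(furan-3-yl)-6-methylnon-5-en-1-yn-1-yl]trimethylsilane | C[Si](C)(C)C#CCC/C=C(\C)CCCc1ccoc1 | intermediate
10 | 3-[(4E)-4-methylnon-4-en-8-yn-1-yl]furan | C#CCC/C=C(\C)CCCc1ccoc1 | intermediate
11 | [(1E,5E)-9-(furan-3-yl)-2,6-dimethylnona-1,5-dien-1-yl]dimethylalumane | C[Al](C)/C=C(\C)CC/C=C(\C)CCCc1ccoc1 | intermediate (not isolated)
12 | 3-[(4E,8E)-9-iodo-4,8-dimethylnona-4,8-dien-1-yl]furan | I/C=C(\C)CC/C=C(\C)CCCc1ccoc1 | intermediate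
13 | 3,3-dimethyl-5-[(3S)-3-methylpent-4-en-1-yl]-1,2,4-trioxolane | C=C[C@@H](C)CCC1OOC(C)(C)O1 | intermediate (not isolated)
14 | (4S)-4-methylhex-5-enal | C=C[C@@H](C)CCC=O | intermediate
15 | (2R,4S)-4-methyl-2-[(phenylamino)oxy]hex-5-enal | C=C[C@@H](C)C[C@@H](ONc1ccccc1)C=O | intermediate (not isolated)
16 | (2R,4S)-4-methyl-2-[(phenylamino)oxy]hex-5-en-1-ol | C=C[C@@H](C)C[C@@H](ONc1ccccc1)CO | intermediate
17 | (2R,4S)-4-methylhex-5-ene-1,2-diol | C=C[C@@H](C)C[C@@H](O)CO | intermediate
18 | (2R,4S)-1-[(tert-butyldimethylsilyl)oxy]-4-methylhex-5-en-2-ol | C=C[C@@H](C)C[C@@H](O)CO[Si](C)(C)C(C)(C)C | intermediate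
19 | (2R,4S)-1-[(tert-butyldimethylsilyl)oxy]-4-methylhex-5-en-2-yl 2-bromopropanoate | C=C[C@@H](C)C[C@@H](OC(=O)C(C)Br)CO[Si](C)(C)C(C)(C)C | intermediate
20 | (2R,4S)-1-hydroxy-4-methylhex-5-en-2-yl 2-bromopropanoate | C=C[C@@H](C)C[C@@H](OC(=O)C(C)Br)CO | intermediate
21 | (2R,4S)-4-methyl-1-oxohex-5-en-2-yl 2-bromopropanoate | C=C[C@@H](C)C[C@@H](OC(=O)C(C)Br)C=O | intermediate
22 | diiodosamarium enolate of 21 (O-bound, trivalent samarium) | C=C[C@@H](C)C[C@@H](OC(=CC)O[Sm](I)I)C=O | intermediate (not isolated)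
23 | (5R)-4-hydroxy-3-methyl-5-[(2S)-2-methylbut-3-en-1-yl]oxolan-2-one | CC1C(O)[C@@H](C[C@H](C)C=C)OC1=O | intermediate
24 | (5R)-5-[(2R)-4-(9-borabicyclo[3.3.1]nonan-9-yl)-2-methylbutyl]-4-hydroxy-3-methyloxolan-2-one | CC1C(O)[C@@H](C[C@H](C)CCB2C3CCCC2CCC3)OC1=O | intermediate (not isolated)
25 | (5R)-5-[(2R,5E,9E)-13-(furan-3-yl)-2,6,10-trimethyltrideca-5,9-dien-1-yl]-4-hydroxy-3-methyloxolan-2-one | CC1C(O)[C@@H](C[C@H](C)CC/C=C(\C)CC/C=C(\C)CCCc2ccoc2)OC1=O | intermediate
26 | (5R)-5-[(2R,5E,9E)-13-(furan-3-yl)-2,6,10-trimethyltrideca-5,9-dien-1-yl]-4-hydroxy-3-methylfuran-2(5H)-one | CC1=C(O)[C@@H](C[C@H](C)CC/C=C(\C)CC/C=C(\C)CCCc2ccoc2)OC1=O | target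

## Step count and risks

Total step count: 17 (steps 1–7 eastern iodide, steps 8–15 western lactone, steps 16–17 union and oxidation).
Longest linear sequence: 10 steps (2 → 26, steps 8–17); the eastern branch reaches the target in 9 steps.

The three steps most likely to fail:

Step 15 (samarium aldol closure). The α-acyloxy aldehyde 21 is labile, and SmI2 could instead reduce the aldehyde or cleave the α-C–O bond. The fallback closes the ring by lactonisation and makes the C3–C4 bond intermolecularly. It sets out from diol 17. TBSOTf and 2,6-lutidine give the bis-silyl ether (2R,4S)-1,2-bis[(tert-butyldimethylsilyl)oxy]-4-methylhex-5-ene F1. HF·pyridine at 0 °C frees only the primary alcohol, giving (2R,4S)-2-[(tert-butyldimethylsilyl)oxy]-4-methylhex-5-en-1-ol F2. Dess–Martin oxidation gives the configurationally robust α-silyloxy aldehyde (2R,4S)-2-[(tert-butyldimethylsilyl)oxy]-4-methylhex-5-enal F3. Addition of the lithium enolate of ethyl propanoate (LiN(i-Pr)2, THF, −78 °C) gives ethyl (4R,6S)-4-[(tert-butyldimethylsilyl)oxy]-3-hydroxy-2,6-dimethyloct-7-enoate F4 as a diastereomer mixture at C2/C3. Aqueous HF in MeCN removes the silyl group and the γ-hydroxy ester lactonises to 23, where the route is rejoined.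

Step 16 (B-alkyl Suzuki–Miyaura on the free hydroxy-lactone). The β-hydroxy lactone may consume borane or suffer in the aqueous carbonate medium. The fallback couples first and builds the ring afterwards. It sets out from silyl ether 18 and iodide 12. Hydroboration of 18 with 9-BBN and coupling with 12 (Pd(dppf)Cl2, AsPh3, Cs2CO3, DMF/H2O) give (2R,4R,7E,11E)-1-[(tert-butyldimethylsilyl)oxy]-15-(furan-3-yl)-4,8,12-trimethylpentadeca-7,11-dien-2-ol F5. Acylation with 2-bromopropanoyl bromide and pyridine gives (2R,4R,7E,11E)-1-[(tert-butyldimethylsilyl)oxy]-15-(furan-3-yl)-4,8,12-trimethylpentadeca-7,11-dien-2-yl 2-bromopropanoate F6. HF·pyridine gives (2R,4R,7E,11E)-15-(furan-3-yl)-1-hydroxy-4,8,12-trimethylpentadeca-7,11-dien-2-yl 2-bromopropanoate F7. Dess–Martin oxidation gives (2R,4R,7E,11E)-15-(furan-3-yl)-4,8,12-trimethyl-1-oxopentadeca-7,11-dien-2-yl 2-bromopropanoate F8. The SmI2 aldol closure of F8 at −78 °C then gives 25, where the route is rejoined; all of these reagents are compatible with the furan and the trisubstituted alkenes.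

Step 17 (final oxidation). The acidic, enolic product can be over-oxidised by the periodinane, and the furan-polyene limits the choice of oxidant. The fallback oxidises before the coupling and carries a protected tetronate through it. It sets out from 23. Oxidation with CrO3/H2SO4 in acetone at 0 °C (usable here because no furan is present) gives (5R)-4-hydroxy-3-methyl-5-[(2S)-2-methylbut-3-en-1-yl]furan-2(5H)-one F9. MOMCl and i-Pr2NEt give the enol ether (5R)-4-(methoxymethoxy)-3-methyl-5-[(2S)-2-methylbut-3-en-1-yl]furan-2(5H)-one F10. Hydroboration with 9-BBN and coupling with 12 under the step-16 conditions give (5R)-5-[(2R,5E,9E)-13-(furan-3-yl)-2,6,10-trimethyltrideca-5,9-dien-1-yl]-4-(methoxymethoxy)-3-methylfuran-2(5H)-one F11. Pyridinium p-toluenesulfonate in MeOH at 40 °C cleaves the vinylogous acetal and gives the target 26, where the route is rejoined.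

## Further compounds

F1 | step 15 | (2R,4S)-1,2-bis[(tert-butyldimethylsilyl)oxy]-4-methylhex-5-ene | C=C[C@@H](C)C[C@@H](O[Si](C)(C)C(C)(C)C)CO[Si](C)(C)C(C)(C)C
F2 | step 15 | (2R,4S)-2-[(tert-butyldimethylsilyl)oxy]-4-methylhex-5-en-1-ol | C=C[C@@H](C)C[C@@H](O[Si](C)(C)C(C)(C)C)CO
F3 | step 15 | (2R,4S)-2-[(tert-butyldimethylsilyl)oxy]-4-methylhex-5-enal | C=C[C@@H](C)C[C@@H](O[Si](C)(C)C(C)(C)C)C=O
F4 | step 15 | ethyl (4R,6S)-4-[(tert-butyldimethylsilyl)oxy]-3-hydroxy-2,6-dimethyloct-7-enoate | CCOC(=O)C(C)C(O)[C@@H](C[C@H](C)C=C)O[Si](C)(C)C(C)(C)C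
F5 | step 16 | (2R,4R,7E,11E)-1-[(tert-butyldimethylsilyl)oxy]-15-(furan-3-yl)-4,8,12-trimethylpentadeca-7,11-dien-2-ol | CC(C)(C)[Si](C)(C)OC[C@H](O)C[C@H](C)CC/C=C(\C)CC/C=C(\C)CCCc1ccoc1
F6 | step 16 | (2R,4R,7E,11E)-1-[(tert-butyldimethylsilyl)oxy]-15-(furan-3-yl)-4,8,12-trimethylpentadeca-7,11-dien-2-yl 2-bromopropanoate | CC(C)(C)[Si](C)(C)OC[C@H](OC(=O)C(C)Br)C[C@H](C)CC/C=C(\C)CC/C=C(\C)CCCc1ccoc1
F7 | step 16 | (2R,4R,7E,11E)-15-(furan-3-yl)-1-hydroxy-4,8,12-trimethylpentadeca-7,11-dien-2-yl 2-bromopropanoate | OC[C@H](OC(=O)C(C)Br)C[C@H](C)CC/C=C(\C)CC/C=C(\C)CCCc1ccoc1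
F8 | step 16 | (2R,4R,7E,11E)-15-(furan-3-yl)-4,8,12-trimethyl-1-oxopentadeca-7,11-dien-2-yl 2-bromopropanoate | O=C[C@H](OC(=O)C(C)Br)C[C@H](C)CC/C=C(\C)CC/C=C(\C)CCCc1ccoc1
F9 | step 17 | (5R)-4-hydroxy-3-methyl-5-[(2S)-2-methylbut-3-en-1-yl]furan-2(5H)-one | CC1=C(O)[C@@H](C[C@H](C)C=C)OC1=O
F10 | step 17 | (5R)-4-(methoxymethoxy)-3-methyl-5-[(2S)-2-methylbut-3-en-1-yl]furan-2(5H)-one | CC1=C(OCOC)[C@@H](C[C@H](C)C=C)OC1=O
F11 | step 17 | (5R)-5-[(2R,5E,9E)-13-(furan-3-yl)-2,6,10-trimethyltrideca-5,9-dien-1-yl]-4-(methoxymethoxy)-3-methylfuran-2(5H)-one | CC1=C(OCOC)[C@@H](C[C@H](C)CC/C=C(\C)CC/C=C(\C)CCCc2ccoc2)OC1=O
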